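**Assumption:** the target SMILES has no stereodescriptor and no stereocentres; its only stereogenic element is the hindered 2,2'-biaryl axis, which is left undefined. The route therefore delivers the compound as written, with the axis uncontrolled (racemic).

**Retrosynthetic overview**
1. Cut the C2–C2' biaryl bond last: oxidative phenol homocoupling of the monomer 5-isopropyl-3,8-dimethyl-1-naphthol (8-hydroxycadalene). C2 is the only ortho site, and the para site C4 is shielded by the C3-methyl and the peri isopropyl.
2. The C3 methyl comes from an ester (reduction, then benzylic hydrogenolysis).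
3. The phenolic ring is built by Stobbe condensation and acylative ring closure onto the one free ortho position of 2-isopropyl-5-methylbenzaldehyde.
4. The aldehyde comes from thymol by replacing C–O with C–C (triflate, Pd formylation).
5. Ring order: the cymene ring is bought (thymol), the phenolic ring is annulated, then the two halves are dimerised.

**Step 1**
Reactants: 1 thymol (2-isopropyl-5-methylphenol); 2 triflic anhydride
Product: 3, 2-isopropyl-5-methylphenyl trifluoromethanesulfonate
Conditions: Tf2O, pyridine, CH2Cl2, 0 °C to rt
Reagents that add atoms: triflic anhydride, O=S(=O)(OS(=O)(=O)C(F)(F)F)C(F)(F)F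
Why: O-sulfonylation of the phenol turns the C–O bond into a cross-coupling handle; nothing else in the molecule reacts.

**Step 2**
Reactants: 3 aryl triflate; 4 carbon monoxide
Product: 5, 2-isopropyl-5-methylbenzaldehyde
Conditions: Pd(OAc)2, dppp, CO (1 atm), Et3SiH, Et3N, DMF, 70 °C
Reagents that add atoms: carbon monoxide, [C-]#[O+]
Why: Pd-catalysed reductive carbonylation (formylation) of an aryl triflate: oxidative addition, CO insertion, then hydride transfer from the silane to the acyl-Pd.

**Step 3**
Reactants: 5 aldehyde; 6 diethyl succinate
Product: 7, (E)-3-(ethoxycarbonyl)-4-(2-isopropyl-5-methylphenyl)but-3-enoic acid (aryl cis to CH2CO2H)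
Conditions: t-BuOK, t-BuOH, reflux; then aq. HCl
Reagents that add atoms: diethyl succinate, CCOC(=O)CCC(=O)OCC
Why: Stobbe condensation of a non-enolisable aryl aldehyde; the paraconate lactone intermediate opens irreversibly to the E half-ester, which has the geometry needed for ring closure.

**Step 4**
Reactants: 7 half-ester; 8 acetic anhydride
Product: 9, ethyl 4-acetoxy-8-isopropyl-5-methyl-2-naphthoate
Conditions: Ac2O, NaOAc, reflux
Reagents that add atoms: acetic anhydride, CC(=O)OC(C)=O
Why: The mixed anhydride undergoes intramolecular Friedel–Crafts acylation (Stobbe benzannulation) at the only free ortho position, next to the ring methyl, and the new naphthol is trapped as its acetate.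

**Step 5**
Reactants: 9 acetoxy ester
Product: 10, 3-(hydroxymethyl)-5-isopropyl-8-methylnaphthalen-1-ol
Conditions: LiAlH4, THF, 0 °C to reflux; aq. acid work-up under N2
Reagents that add atoms: none
Why: Hydride reduction takes the ethyl ester to the primary alcohol and cleaves the aryl acetate in the same operation.

**Step 6**
Reactants: 10 naphthylmethanol
Product: 11, 5-isopropyl-3,8-dimethylnaphthalen-1-ol (8-hydroxycadalene)
Conditions: H2 (1 atm), 10% Pd/C, AcOH, cat. HClO4, rt; stop at 1 equiv H2
Reagents that add atoms: none
Why: Acid-assisted catalytic hydrogenolysis of the naphthylmethyl C–O bond gives the methyl group, and the naphthol ring and OH survive at 1 atm and room temperature.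

**Step 7**
Reactants: 11 naphthol (2 equiv)
Product: 12, Parviflorene H (5,5'-diisopropyl-3,3',8,8'-tetramethyl-[2,2'-binaphthalene]-1,1'-diol), racemic about the axis
Conditions: (t-BuO)2 (0.6–1.0 equiv), PhCl, reflux, Ar
Reagents that add atoms: none
Why: Oxidative phenol homocoupling: t-BuO• abstracts the O–H hydrogen, the naphthoxyl radical dimerises at C2 because C4 is blocked by the C3-methyl and peri isopropyl, and tautomerisation gives the binaphthol; the axis forms without control, matching the undefined target.

**Compound list**
1 | thymol (2-isopropyl-5-methylphenol) | Cc1ccc(C(C)C)c(O)c1 | starting material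
2 | trifluoromethanesulfonic anhydride | O=S(=O)(OS(=O)(=O)C(F)(F)F)C(F)(F)F | starting material
3 | 2-isopropyl-5-methylphenyl trifluoromethanesulfonate | Cc1ccc(C(C)C)c(OS(=O)(=O)C(F)(F)F)c1 | intermediate
4 | carbon monoxide | [C-]#[O+] | starting material
5 | 2-isopropyl-5-methylbenzaldehyde | Cc1ccc(C(C)C)c(C=O)c1 | intermediate
6 | diethyl succinate | CCOC(=O)CCC(=O)OCC | starting material
7 | (E)-3-(ethoxycarbonyl)-4-(2-isopropyl-5-methylphenyl)but-3-enoic acid | CCOC(=O)/C(CC(=O)O)=C/c1cc(C)ccc1C(C)C | intermediate
8 | acetic anhydride | CC(=O)OC(C)=O | starting material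
9 | ethyl 4-acetoxy-8-isopropyl-5-methyl-2-naphthoate | CCOC(=O)c1cc(OC(C)=O)c2c(C)ccc(C(C)C)c2c1 | intermediate
10 | 3-(hydroxymethyl)-5-isopropyl-8-methylnaphthalen-1-ol | OCc1cc(O)c2c(C)ccc(C(C)C)c2c1 | intermediate
11 | 5-isopropyl-3,8-dimethylnaphthalen-1-ol | Cc1cc(O)c2c(C)ccc(C(C)C)c2c1 | intermediate
12 | Parviflorene H | Cc1cc2c(C(C)C)ccc(C)c2c(O)c1-c1c(C)cc2c(C(C)C)ccc(C)c2c1O | target

**Total steps:** 7. **Longest linear sequence:** 7 (fully linear from thymol).

**Three steps most likely to fail, with fallbacks**
1. **Step 7 (oxidative coupling).** Risks are over-oxidation to quinones and some C4 coupling. Fallback: make the bond by a site-defined coupling instead. Protect 11 as its MOM ether, ortho-lithiate at C2 (the only ortho position), quench with I2, homocouple the 2-iodide with Cu (Ullmann), then remove MOM with HCl/MeOH.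
2. **Step 2 (Pd formylation of a hindered ortho-isopropyl triflate).** Risks are slow oxidative addition and reduction to p-cymene. Fallback: drop the aldehyde/Stobbe sequence. Mono-α-arylate acetone with thymyl tosylate under Pd, run a Horner–Wadsworth–Emmons reaction on the arylacetone, saponify to the 3-methyl-4-arylbutenoic acid, and cyclise with Ac2O/NaOAc. This gives the acetate of 11 with the C3 methyl already in place, so steps 5–6 are not needed.
3. **Step 6 (hydrogenolysis of the naphthylmethanol).** Risks are ring over-reduction or a sluggish reaction. Fallback: deoxygenate by substitution instead of hydrogenolysis. Convert 10 to the naphthylmethyl bromide (PBr3, 0 °C) and reduce the C–Br bond with Zn/AcOH or LiAlH4.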